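Sunday's target fell by 0.0230 M between 13 min and 22 min, and I built my reckoning on that fall.

| setting | Tuesday's | Sunday's | Monday's |
|---|---|---|---|
| starting material | 0.600 M | 0.600 M | 0.600 M |
| coupling partner | 0.900 M | 2.70 M | 0.900 M |
| time |  |  | 130 min |

| run | time / min | [target] / M |
|---|---|---|
| Tuesday's run | 0.88 | 0.032 |
| Tuesday's run | 1.5 | 0.053 |
| Tuesday's run | 2.6 | 0.091 |
| Tuesday's run | 4.4 | 0.130 |
| Tuesday's run | 7.5 | 0.183 |
| Tuesday's run | 13 | 0.244 |
| Tuesday's run | 22 | 0.277 |
| Sunday's run | 0.88 | 0.087 |
| Sunday's run | 1.5 | 0.142 |
| Sunday's run | 2.6 | 0.215 |
| Sunday's run | 4.4 | 0.297 |
| Sunday's run | 7.5 | 0.361 |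
| Sunday's run | 13 | 0.386 |
| Sunday's run | 22 | 0.363 |

(standard deviation of a reading: 0.003 M)

- Overall: starting material + coupling partner -> target.
- Constant volume, constant temperature.
- "The second partner" is coupling partner.
- An order is taken over about fifteen percent of the charge, up and down.

1. reaction order in [coupling partner] at the outset, round the charge of the Tuesday's run, defined at two percent of the starting material turned into target
2. target in the Monday's run at 130 min, as a share of the starting material charged
3. which of these the readings show (the two partners rest in a complex / the product speeds the reaction / the product reacts on with the second partner)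

I read the table column against column. Sunday's coupling partner was 3.00 times Tuesday's, and Sunday's first reading was 2.72 times Tuesday's. That gives an order of 0.910. Tuesday's first reading carries 9.38% of scatter, so I took the order as one, with no sign of a complex.

Down Tuesday's column, the mean rate sank from 0.0364 M min⁻¹ before the first reading to 0.0171 M min⁻¹ between 4.4 min and 7.5 min. So the product did not speed the reaction.

Then I followed one target molecule through Sunday's last two rows. Tuesday's first reading gave a forward constant of 0.0673 L mol⁻¹ min⁻¹. Between those rows, Sunday's c(target) averaged 0.374 M. Counting target alone, that left at most 0.225 M of starting material and 2.33 M of coupling partner, since any further product takes more of both. On those upper figures, forward alone would have made 0.0353 M min⁻¹. Target fell at 0.00256 M min⁻¹, much slower than that. So I read Sunday's flask as near equilibrium, with target going back and forming again.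

Per unit of target, Sunday's c(target) sank on net at 0.00682 min⁻¹. That is a net figure, with re-formation still feeding target, and not the rate of the exit itself. I took the exit to be reaction with the coupling partner, and dividing by c(coupling partner) gave 0.00293 L mol⁻¹ min⁻¹. This is my net drain constant, the net fall of c(target) per minute, per unit of target and per unit of c(coupling partner).

Monday's charge was Tuesday's, so I started from Tuesday's last reading, 0.277 M at 22 min, with c(coupling partner) near 0.623 M. The net drain there is pseudo-first-order at 0.00183 min⁻¹. Over 108 min it leaves 0.227 M, which is 37.9% of the charge.

The forecast gave order 0.95, 18% (from 8% to 30%) and the product reacts on with the second partner, saying "That loss depends only weakly on the partner, so it looks saturated.", and my share stood above its figure.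

The flask gave order 1.0, 37.7% and the product reacts on with the second partner.

    starting material + coupling partner ⇌ target + by-product (0.07020 L mol⁻¹ min⁻¹, 0.1278 L mol⁻¹ min⁻¹)
    target + coupling partner → side product (0.005490 L mol⁻¹ min⁻¹)

In Tuesday's flask, the forward step ran against the return of target with by-product, and target reached a quarter of the charge at 5.32 min. In Monday's flask, target went on to side product with the coupling partner while the forward step still made target, and c(target) sank on net at 0.00189 min⁻¹ on average from Tuesday's last reading. Over my 0.623 M of coupling partner that is 0.00303 L mol⁻¹ min⁻¹, beside my net drain constant of 0.00293 L mol⁻¹ min⁻¹, and target stood at 37.7% at 130 min.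

Readings and results stem from a simulated flask on assumed constants; the scatter is artificial.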